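**Assumption:** the SMILES is read as (3R) at the lactone carbinol carbon with an (E)-6′ alkene in the side chain; dienes 6 and 9 are bought as catalogue reagents.

## Retrosynthetic overview

1. Lactone ring (formed last): ester C–O bond, from a methyl 6-(2-hydroxyalkyl)salicylate by attack of the C9 carbinol on the C1 ester (polyketide numbering, C1 = ester carbon).
2. Benzene ring (formed before the lactone): C2–C7 bond by aldol condensation and aromatisation of a linear (9R)-9-hydroxy-3,7-dioxo-5-enoate, i.e. a C16 fatty-acyl unit extended by four acetate units.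
3. That chain is released in the flask from the adduct of 1-methoxy-1,3-bis(trimethylsilyloxy)butadiene (C1–C4) and an (R)-2-alkyl-2,3-dihydro-4H-pyran-4-one (C5–C9 plus tail), a transient ring that carries the stereocentre.
4. Dihydropyranone: catalytic enantioselective formal hetero-Diels–Alder reaction of (E)-hexadec-7-enal with Danishefsky's diene.
5. Aldehyde: dec-1-yne plus ethyl 6-bromohexanoate by hydrozirconation/cross-coupling (E alkene), then partial reduction. Ring order: dihydropyranone (transient), then benzene ring, then lactone.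

## Route

**Step 1**
Reactants: 1 dec-1-yne; 2 ethyl 6-bromohexanoate
Product: 4 ethyl (E)-hexadec-7-enoate, via (E)-dec-1-enylzirconocene chloride 3 (not isolated)
Conditions: Cp2Zr(H)Cl (1.0 equiv), THF, 20 °C; then 2, Pd(acac)2 (2.5 mol %), LiBr (2 equiv), THF/NMP, 55 °C
Reagents that add atoms: none
Why: Syn hydrozirconation of the terminal alkyne puts zirconium on the terminal carbon and fixes the E geometry, and the alkenylzirconium then undergoes palladium-catalysed Negishi-type sp2–sp3 cross-coupling with the primary alkyl bromide with retention of geometry and tolerance of the ester.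

**Step 2**
Reactants: 4 ethyl (E)-hexadec-7-enoate
Product: 5 (E)-hexadec-7-enal
Conditions: iBu2AlH (DIBAL-H, 1.05 equiv), CH2Cl2, −78 °C; aq. potassium sodium tartrate (KNaC4H4O6) work-up
Reagents that add atoms: none
Why: At −78 °C the aluminium hemiacetal formed by hydride addition to the ester survives until hydrolytic work-up, so the DIBAL-H partial reduction stops at the aldehyde and the isolated alkene is untouched.

**Step 3**
Reactants: 5 (E)-hexadec-7-enal; 6 (E)-1-methoxy-3-(trimethylsilyloxy)buta-1,3-diene (Danishefsky's diene)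
Product: 8 (R)-2-[(E)-pentadec-6-enyl]-2,3-dihydro-4H-pyran-4-one, via silyl aldol adduct 7 (not isolated)
Conditions: (S)-BINOL (20 mol %), Ti(OiPr)4 (10 mol %), 4 Å MS, Et2O, −20 °C; then TFA, CH2Cl2, 0 °C
Reagents that add atoms: none
Why: BINOL/Ti(OiPr)4-catalysed enantioselective Mukaiyama aldol addition of the diene to the Si face of the aldehyde (the sense expected for the S ligand, as in the Keck allylation), followed by acid-promoted cyclisation with loss of methanol (Keck-type formal hetero-Diels–Alder reaction), sets the only stereocentre as R under catalyst control.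

**Step 4**
Reactants: 8 (R)-2-[(E)-pentadec-6-enyl]-2,3-dihydro-4H-pyran-4-one; 9 1-methoxy-1,3-bis(trimethylsilyloxy)buta-1,3-diene (Chan's diene)
Product: 15 (3R)-8-hydroxy-3-[(6E)-pentadec-6-en-1-yl]-3,4-dihydro-1H-isochromen-1-one, via bis-silyl Michael adduct 10 (not isolated), via keto ester pyranone 11 (not isolated), via open-chain dioxo enoate 12 (not isolated), via cyclic aldol 13 (not isolated), via hydroxy salicylate 14 (not isolated)
Conditions: Me3SiOTf (0.2 equiv), 9 (1.2 equiv), CH2Cl2, −78 °C; then MeOH (5 equiv), DBU (3 equiv), −78 → 40 °C; then p-TsOH·H2O (4 equiv), 40 °C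
Reagents that add atoms: none
Why: Proposed new method: Me3SiOTf-catalysed vinylogous Mukaiyama–Michael addition of the diene terminus to the enol-ether carbon of the vinylogous ester gives 10, whose desilylated form 11 has the new ring C–O bond β to two ketones, so base opens it by retro-oxa-Michael (E1cB) to the polyketide-like chain 12, whose C2 methylene closes onto the C7 ketone (intramolecular aldol, 13), dehydration and enolisation aromatise to 14, and acid closes the lactone through the C9 hydroxyl, no bond to the stereocentre being made or broken so that R is retained; the closest known reactions are the addition of 1,3-bis(silyloxy)dienes to chromones followed by base-induced retro-Michael/aldol/lactonisation to benzo[c]chromen-6-ones, and the Chan-type formal [3+3] cyclisation of such dienes with 3-alkoxy-enones to salicylates.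

## Compound list

1 | dec-1-yne | CCCCCCCCC#C | starting material
2 | ethyl 6-bromohexanoate | CCOC(=O)CCCCCBr | starting material
3 | (E)-dec-1-enylzirconocene chloride | CCCCCCCC/C=C/[Zr](Cl)(C1C=CC=C1)C1C=CC=C1 | intermediate (not isolated)
4 | ethyl (E)-hexadec-7-enoate | CCCCCCCC/C=C/CCCCCC(=O)OCC | intermediate
5 | (E)-hexadec-7-enal | CCCCCCCC/C=C/CCCCCC=O | intermediate
6 | (E)-1-methoxy-3-(trimethylsilyloxy)buta-1,3-diene | CO/C=C/C(=C)O[Si](C)(C)C | starting material
7 | (1E,5R,11E)-1-methoxy-5-(trimethylsilyloxy)icosa-1,11-dien-3-one | CCCCCCCC/C=C/CCCCC[C@@H](O[Si](C)(C)C)CC(=O)/C=C/OC | intermediate (not isolated)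
8 | (R)-2-[(E)-pentadec-6-enyl]-2,3-dihydro-4H-pyran-4-one | CCCCCCCC/C=C/CCCCC[C@@H]1CC(=O)C=CO1 | intermediate
9 | 1-methoxy-1,3-bis(trimethylsilyloxy)buta-1,3-diene (geometry at C1=C2 as supplied; it has no bearing on the product) | COC(O[Si](C)(C)C)=CC(=C)O[Si](C)(C)C | starting material
10 | (2R)-6-[4-methoxy-2-oxo-4-(trimethylsilyloxy)but-3-enyl]-2-[(E)-pentadec-6-enyl]-4-(trimethylsilyloxy)-3,6-dihydro-2H-pyran (C6 epimers, mainly 2,6-trans; this centre is erased in the same flask) | COC(O[Si](C)(C)C)=CC(=O)CC1C=C(O[Si](C)(C)C)C[C@@H](CCCCC/C=C/CCCCCCCC)O1 | intermediate (not isolated)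
11 | methyl 3-oxo-4-[(6R)-4-oxo-6-[(E)-pentadec-6-enyl]oxan-2-yl]butanoate (C2 epimers of the oxane) | COC(=O)CC(=O)CC1CC(=O)C[C@@H](CCCCC/C=C/CCCCCCCC)O1 | intermediate (not isolated)
12 | methyl (5Z,9R,15E)-9-hydroxy-3,7-dioxotetracosa-5,15-dienoate (5E and 5Z interconvert through the dienolate; 5Z cyclises) | COC(=O)CC(=O)C/C=C\C(=O)C[C@H](O)CCCCC/C=C/CCCCCCCC | intermediate (not isolated)
13 | methyl 2-hydroxy-2-[(2R,8E)-2-hydroxyheptadec-8-enyl]-6-oxocyclohex-3-ene-1-carboxylate (ring centres transient, undefined) | COC(=O)C1C(=O)CC=CC1(O)C[C@H](O)CCCCC/C=C/CCCCCCCC | intermediate (not isolated)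
14 | methyl 2-hydroxy-6-[(2R,8E)-2-hydroxyheptadec-8-enyl]benzoate | COC(=O)c1c(O)cccc1C[C@H](O)CCCCC/C=C/CCCCCCCC | intermediate (not isolated)
15 | (3R)-8-hydroxy-3-[(6E)-pentadec-6-en-1-yl]-3,4-dihydro-1H-isochromen-1-one | CCCCCCCC/C=C/CCCCC[C@@H]1Cc2cccc(O)c2C(=O)O1 | target

## Summary

Total step count: 4. Longest linear sequence: 4 steps (1 + 2 → 4 → 5 → 8 → 15).

## Steps most likely to fail, with fallbacks

**Step 4 (one-flask Michael / ring-opening / aldol aromatisation / lactonisation).** The risks are:
- retro-oxa-Michael opening on the carbinol side, or E1cB loss of the C9 oxygen from 12, which would erode the ee or give a styrenyl salicylate;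
- slow ring opening, because the leaving group is an alkoxide and not a phenoxide;
- incomplete lactonisation.

The design counters the first risk because only the desired C–O bond is β to two carbonyl groups, and its cleavage is pulled forward by irreversible aromatisation. An aldol-first pathway on intact 11, giving a bridged bicycle that then loses the ring oxygen, converges on 14 and never exposes the carbinol C–O bond.

Fallback: it sets out from 5. The aldol stage of step 3 is run with 6 under the same (S)-BINOL/Ti(OiPr)4 catalysis but worked up with aqueous NaHCO3 in place of the TFA stage, giving the open-chain (1E,5R,11E)-5-hydroxy-1-methoxyicosa-1,11-dien-3-one F1. TBSOTf/2,6-lutidine converts it to (1E,5R,11E)-5-(tert-butyldimethylsilyloxy)-1-methoxyicosa-1,11-dien-3-one F2. A TiCl4-mediated Chan-type formal [3+3] cyclocondensation of F2 with 9 (CH2Cl2, −78 → 20 °C) forms the same C2–C7 bond and aromatises directly to methyl 2-hydroxy-6-[(2R,8E)-2-(tert-butyldimethylsilyloxy)heptadec-8-enyl]benzoate F3, with the carbinol oxygen capped so that it can neither leave nor re-add. Aqueous HF in MeCN removes the silyl group, and the route is rejoined at 14, which lactonises to 15 under acid as in the last stage of step 4.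

**Step 3 (enantioselective formal hetero-Diels–Alder reaction).** The risks are an ee below the needed level for this long, enolisable aldehyde, and a sense of induction that rests on analogy. The configuration of 8 should be checked before step 4; (R)-BINOL is substituted if the sense is reversed.

Fallback: it sets out from 5. SnCl2-catalysed Roskamp homologation with ethyl diazoacetate gives ethyl (E)-3-oxooctadec-9-enoate F4. Noyori hydrogenation with RuCl2[(R)-BINAP] (H2, EtOH), which should spare the isolated disubstituted alkene, gives ethyl (3R,9E)-3-hydroxyoctadec-9-enoate F5 with the well-established sense for β-keto esters. MeNH(OMe)·HCl/iPrMgCl gives (3R,9E)-3-hydroxy-N-methoxy-N-methyloctadec-9-enamide F6. Excess HC≡CMgBr gives (5R,11E)-5-hydroxyicos-11-en-1-yn-3-one F7. AgOTf-catalysed 6-endo-dig oxa-Michael cyclisation then rejoins the route at 8.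

**Step 1 (alkenylzirconium/alkyl bromide cross-coupling).** The risks are β-hydride elimination or homocoupling lowering the yield, and partial reduction of the ester by residual Cp2Zr(H)Cl.

Fallback: it sets out from 1. Lithium dec-1-ynide (n-BuLi, THF/DMPU; two equivalents, the first acting as base for the hydroxyl) is alkylated with 6-bromohexan-1-ol to give hexadec-7-yn-1-ol F8. Na in liquid NH3 gives (E)-hexadec-7-en-1-ol F9 as the pure E isomer by anti dissolving-metal reduction. Dess–Martin oxidation rejoins the route at 5, which also bypasses 4 and the partial reduction of step 2.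

## Further compounds

F1 | step 4 | (1E,5R,11E)-5-hydroxy-1-methoxyicosa-1,11-dien-3-one | CCCCCCCC/C=C/CCCCC[C@@H](O)CC(=O)/C=C/OC
F2 | step 4 | (1E,5R,11E)-5-(tert-butyldimethylsilyloxy)-1-methoxyicosa-1,11-dien-3-one | CCCCCCCC/C=C/CCCCC[C@@H](O[Si](C)(C)C(C)(C)C)CC(=O)/C=C/OC
F3 | step 4 | methyl 2-hydroxy-6-[(2R,8E)-2-(tert-butyldimethylsilyloxy)heptadec-8-enyl]benzoate | COC(=O)c1c(O)cccc1C[C@H](O[Si](C)(C)C(C)(C)C)CCCCC/C=C/CCCCCCCC
F4 | step 3 | ethyl (E)-3-oxooctadec-9-enoate | CCCCCCCC/C=C/CCCCCC(=O)CC(=O)OCC
F5 | step 3 | ethyl (3R,9E)-3-hydroxyoctadec-9-enoate | CCCCCCCC/C=C/CCCCC[C@@H](O)CC(=O)OCC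
F6 | step 3 | (3R,9E)-3-hydroxy-N-methoxy-N-methyloctadec-9-enamide | CCCCCCCC/C=C/CCCCC[C@@H](O)CC(=O)N(C)OC
F7 | step 3 | (5R,11E)-5-hydroxyicos-11-en-1-yn-3-one | CCCCCCCC/C=C/CCCCC[C@@H](O)CC(=O)C#C
F8 | step 1 | hexadec-7-yn-1-ol | CCCCCCCCC#CCCCCCCO
F9 | step 1 | (E)-hexadec-7-en-1-ol | CCCCCCCC/C=C/CCCCCCO
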